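**Retrosynthetic overview**
- Leprolomin is traced back, through chelation-directed O-demethylation of ring A, O-debenzylation of ring B and one C-acetylation on each ring, to a diaryl ether whose A-ring (3,5-dimethoxy-4-methylphenyl) is symmetric.
- The diaryl ether C–O bond is cut to a hindered B-ring phenol and an unhindered A-ring bromide (Ullmann coupling).
- The B-ring phenol comes from Baeyer–Villiger oxidation of dibenzylated 2,6-dihydroxy-4-methoxy-3-methylacetophenone. The key C–C bond, ring carbon to the future C-methyl carbon, is made by an intermolecular Mannich reaction (phenol + CH2O + Me2NH) followed by C–N hydrogenolysis.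
- The A-ring bromide comes from 2,6-dimethoxytoluene by sterically controlled C–H borylation and bromodeboronation.
- No ring is built, because both benzene rings are bought. The symmetry of each precursor, or the presence of a single free position, fixes all regiochemistry.

Assumption: leprolomin has no stereocentre and its SMILES carries no stereodescriptor, so it is made as one achiral compound and no configuration has to be set.

**Step 1**
Reactants: 1 2',4',6'-trihydroxyacetophenone
Product: 2 1-(2,6-dihydroxy-4-methoxyphenyl)ethan-1-one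
Conditions: Me2SO4 (1.0 equiv), K2CO3 (1.0 equiv), acetone, reflux
Reagents that add atoms: dimethyl sulfate, COS(=O)(=O)OC
Why: In this Williamson-type O-methylation the 4-OH is the most acidic hydroxyl and the only one not hydrogen-bonded to the acetyl C=O, so one equivalent of reagent alkylates it preferentially.

**Step 2**
Reactants: 2 1-(2,6-dihydroxy-4-methoxyphenyl)ethan-1-one; 3 formaldehyde; 4 dimethylamine
Product: 6 1-{3-[(dimethylamino)methyl]-2,6-dihydroxy-4-methoxyphenyl}ethan-1-one, via dimethylmethyleneiminium ion 5 (not isolated)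
Conditions: 37% aq CH2O (1.0 equiv), 40% aq Me2NH (1.1 equiv), EtOH, 0 °C → rt
Reagents that add atoms: none
Why: In this intermolecular three-component phenolic Mannich reaction the iminium ion is attacked by ring carbon C3 (ortho/para to three oxygen donors, and equivalent to C5 by symmetry, so only one mono-adduct exists), while 1.0 equiv of CH2O under cold non-acidic conditions suppresses bis-aminomethylation, methylene-bridged dimers and reaction at the acetyl CH3.

**Step 3**
Reactants: 6 1-{3-[(dimethylamino)methyl]-2,6-dihydroxy-4-methoxyphenyl}ethan-1-one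
Product: 7 1-(2,6-dihydroxy-4-methoxy-3-methylphenyl)ethan-1-one
Conditions: H2 (4 bar), 10% Pd/C, MeOH, 50 °C
Reagents that add atoms: none
Why: Catalytic hydrogenolysis cleaves the activated benzylic C–N bond of the phenolic Mannich base to give Ar–CH3, and the doubly chelated, vinylogous-acid-like aryl ketone is not reduced.

**Step 4**
Reactants: 7 1-(2,6-dihydroxy-4-methoxy-3-methylphenyl)ethan-1-one
Product: 8 1-[2,6-bis(benzyloxy)-4-methoxy-3-methylphenyl]ethan-1-one
Conditions: BnBr (2.5 equiv), K2CO3 (3 equiv), TBAI (cat.), DMF, 65 °C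
Reagents that add atoms: benzyl bromide, BrCc1ccccc1
Why: Warm K2CO3 in DMF breaks the chelation, so this Williamson etherification benzylates both ortho-hydroxyls and marks them as the two oxygens that will later be freed without touching any OMe.

**Step 5**
Reactants: 8 1-[2,6-bis(benzyloxy)-4-methoxy-3-methylphenyl]ethan-1-one
Product: 9 2,6-bis(benzyloxy)-4-methoxy-3-methylphenyl acetate
Conditions: mCPBA (1.5 equiv), TFA (1 equiv), CH2Cl2, 0 °C → rt, dark
Reagents that add atoms: m-chloroperoxybenzoic acid, OOC(=O)c1cccc(Cl)c1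
Why: In this Baeyer–Villiger oxidation the very electron-rich, out-of-plane aryl group migrates far better than methyl, which places the fourth ring oxygen exactly between the two benzyloxy groups.

**Step 6**
Reactants: 9 2,6-bis(benzyloxy)-4-methoxy-3-methylphenyl acetate
Product: 10 2,6-bis(benzyloxy)-4-methoxy-3-methylphenol
Conditions: K2CO3 (cat.), degassed MeOH, rt, Ar
Reagents that add atoms: none
Why: Base-catalysed transesterification (methanolysis) of the labile aryl acetate frees the phenol, with air excluded because the product is an easily oxidised hydroquinone monoether.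

**Step 7**
Reactants: 11 2,6-dimethoxytoluene
Product: 12 2-(3,5-dimethoxy-4-methylphenyl)-4,4,5,5-tetramethyl-1,3,2-dioxaborolane
Conditions: B2pin2 (1.0 equiv), [Ir(OMe)(cod)]2 (1.5 mol %), dtbpy (3 mol %), THF, 80 °C
Reagents that add atoms: bis(pinacolato)diboron, CC1(C)OB(OC1(C)C)B1OC(C)(C)C(C)(C)O1
Why: Iridium-catalysed C–H borylation is sterically controlled, so it functionalises the only C–H without an ortho substituent (para to CH3), a position that electrophilic substitution cannot reach.

**Step 8**
Reactants: 12 2-(3,5-dimethoxy-4-methylphenyl)-4,4,5,5-tetramethyl-1,3,2-dioxaborolane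
Product: 13 5-bromo-1,3-dimethoxy-2-methylbenzene
Conditions: CuBr2 (3 equiv), MeOH/H2O 1:1, 80 °C
Reagents that add atoms: copper(II) bromide, [Cu+2].[Br-].[Br-]
Why: Copper(II)-mediated bromodeboronation proceeds by transmetalation and C–Br reductive elimination, so it replaces boron ipso and does not act as a Br+ source on the activated ring positions.

**Step 9**
Reactants: 10 2,6-bis(benzyloxy)-4-methoxy-3-methylphenol; 13 5-bromo-1,3-dimethoxy-2-methylbenzene
Product: 14 1,3-bis(benzyloxy)-2-(3,5-dimethoxy-4-methylphenoxy)-5-methoxy-4-methylbenzene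
Conditions: CuI (10 mol %), picolinic acid (20 mol %), K3PO4 (2 equiv), DMSO, 90 °C, Ar
Reagents that add atoms: none
Why: This ligand-accelerated Ullmann diaryl ether synthesis pairs the electron-rich 2,6-disubstituted phenoxide with a bromide that has no ortho substituent, so all the steric load sits on one partner only.

**Step 10**
Reactants: 14 1,3-bis(benzyloxy)-2-(3,5-dimethoxy-4-methylphenoxy)-5-methoxy-4-methylbenzene
Product: 15 1-{6-[3-acetyl-2,6-bis(benzyloxy)-4-methoxy-5-methylphenoxy]-2,4-dimethoxy-3-methylphenyl}ethan-1-one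
Conditions: AcOH (6 equiv), TFAA (6 equiv), 85% H3PO4 (cat.), CH2Cl2, 0 °C → rt
Reagents that add atoms: acetic acid, CC(=O)O
Why: This twofold Friedel–Crafts acylation uses the mixed anhydride and no metal Lewis acid, so the benzyl ethers survive; ring B has one free position, ring A has two equivalent ones, and each ring is deactivated after one acetyl, so a single diketone results.

**Step 11**
Reactants: 15 1-{6-[3-acetyl-2,6-bis(benzyloxy)-4-methoxy-5-methylphenoxy]-2,4-dimethoxy-3-methylphenyl}ethan-1-one
Product: 16 1-[6-(3-acetyl-2,6-dihydroxy-4-methoxy-5-methylphenoxy)-2,4-dimethoxy-3-methylphenyl]ethan-1-one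
Conditions: H2 (1 atm), 10% Pd/C, EtOAc/MeOH, rt
Reagents that add atoms: none
Why: Catalytic hydrogenolysis of the two aryl benzyl ethers at 1 atm is much faster than reduction of the hindered, electron-rich aryl ketones and leaves all methyl ethers and the diaryl ether intact.

**Step 12**
Reactants: 16 1-[6-(3-acetyl-2,6-dihydroxy-4-methoxy-5-methylphenoxy)-2,4-dimethoxy-3-methylphenyl]ethan-1-one
Product: 17 leprolomin (1-[6-(3-acetyl-2,6-dihydroxy-4-methoxy-5-methylphenoxy)-2-hydroxy-4-methoxy-3-methylphenyl]ethan-1-one)
Conditions: BCl3 (4 equiv, 1 M in CH2Cl2), CH2Cl2, −78 → 0 °C; then aq HCl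
Reagents that add atoms: none
Why: In this chelation-directed BCl3 ether cleavage the ring-A acetyl delivers boron only to its single ortho-OMe, while the ring-B carbonyl is already locked in a six-membered boron chelate with its ortho-OH, so the ring-B OMe and the non-chelated ring-A 4-OMe are kept.

**Compound list**
1 | 2',4',6'-trihydroxyacetophenone | CC(=O)c1c(O)cc(O)cc1O | starting material
2 | 1-(2,6-dihydroxy-4-methoxyphenyl)ethan-1-one | CC(=O)c1c(O)cc(OC)cc1O | intermediate
3 | formaldehyde | C=O | starting material
4 | dimethylamine | CNC | starting material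
5 | dimethylmethyleneiminium ion (not isolated) | C=[N+](C)C | intermediate
6 | 1-{3-[(dimethylamino)methyl]-2,6-dihydroxy-4-methoxyphenyl}ethan-1-one | CC(=O)c1c(O)cc(OC)c(CN(C)C)c1O | intermediate
7 | 1-(2,6-dihydroxy-4-methoxy-3-methylphenyl)ethan-1-one | CC(=O)c1c(O)cc(OC)c(C)c1O | intermediate
8 | 1-[2,6-bis(benzyloxy)-4-methoxy-3-methylphenyl]ethan-1-one | CC(=O)c1c(OCc2ccccc2)cc(OC)c(C)c1OCc1ccccc1 | intermediate
9 | 2,6-bis(benzyloxy)-4-methoxy-3-methylphenyl acetate | CC(=O)Oc1c(OCc2ccccc2)cc(OC)c(C)c1OCc1ccccc1 | intermediate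
10 | 2,6-bis(benzyloxy)-4-methoxy-3-methylphenol | Oc1c(OCc2ccccc2)cc(OC)c(C)c1OCc1ccccc1 | intermediate
11 | 2,6-dimethoxytoluene | COc1cccc(OC)c1C | starting material
12 | 2-(3,5-dimethoxy-4-methylphenyl)-4,4,5,5-tetramethyl-1,3,2-dioxaborolane | COc1cc(B2OC(C)(C)C(C)(C)O2)cc(OC)c1C | intermediate
13 | 5-bromo-1,3-dimethoxy-2-methylbenzene | COc1cc(Br)cc(OC)c1C | intermediate
14 | 1,3-bis(benzyloxy)-2-(3,5-dimethoxy-4-methylphenoxy)-5-methoxy-4-methylbenzene | COc1cc(Oc2c(OCc3ccccc3)cc(OC)c(C)c2OCc2ccccc2)cc(OC)c1C | intermediate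
15 | 1-{6-[3-acetyl-2,6-bis(benzyloxy)-4-methoxy-5-methylphenoxy]-2,4-dimethoxy-3-methylphenyl}ethan-1-one | COc1cc(Oc2c(OCc3ccccc3)c(C)c(OC)c(C(C)=O)c2OCc2ccccc2)c(C(C)=O)c(OC)c1C | intermediate
16 | 1-[6-(3-acetyl-2,6-dihydroxy-4-methoxy-5-methylphenoxy)-2,4-dimethoxy-3-methylphenyl]ethan-1-one | COc1cc(Oc2c(O)c(C)c(OC)c(C(C)=O)c2O)c(C(C)=O)c(OC)c1C | intermediate
17 | leprolomin (achiral) | COc1cc(Oc2c(O)c(C)c(OC)c(C(C)=O)c2O)c(C(C)=O)c(O)c1C | target

**Step count and risks**
Total step count: 12. Longest linear sequence: 10 (steps 1–6, then 9–12). Steps 7–8 form the short second branch.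

**Step 5 (Baeyer–Villiger oxidation).** The di-ortho-substituted ketone may add peracid slowly, and the electron-rich ring may be over-oxidised.
- The fallback sets out from 8 and comes back at 10, bypassing 9 and step 6. It replaces the peracid route by a benzylic hydroperoxide (Hock-type) rearrangement.
- Compound 8 is reduced with LiAlH4 in THF to racemic 1-[2,6-bis(benzyloxy)-4-methoxy-3-methylphenyl]ethan-1-ol F1.
- With 50% H2O2 and BF3·OEt2 in CH2Cl2 at 0 °C, F1 ionises and is trapped as racemic 1-[2,6-bis(benzyloxy)-4-methoxy-3-methylphenyl]ethyl hydroperoxide F2.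
- F2 undergoes acid-induced aryl migration to oxygen in the same flask, and the resulting hemiacetal collapses to phenol 10.

**Step 9 (Ullmann coupling).** The phenol is doubly ortho-substituted and can be oxidised by copper.
- The fallback sets out from 12 (together with 10) and comes back at 14. It replaces copper catalysis by metal-free O-arylation with a diaryliodonium salt.
- Compound 12 is cleaved with NaIO4/NH4OAc in acetone/water to (3,5-dimethoxy-4-methylphenyl)boronic acid F3.
- 4-Iodoanisole is oxidised with mCPBA/BF3·OEt2 in CH2Cl2, and F3 is added at low temperature. Regiospecific ipso substitution at boron gives (3,5-dimethoxy-4-methylphenyl)(4-methoxyphenyl)iodonium tetrafluoroborate F4.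
- The potassium phenoxide of 10 (t-BuOK, THF, 0 → 40 °C) then undergoes ligand coupling at iodine(III). The less electron-rich 3,5-dimethoxy-4-methylphenyl group is transferred, giving 14.

**Step 10 (double acetylation next to benzyl ethers).** Acid may cause benzyl loss or C-benzylation, and conversion at the crowded positions may be incomplete.
- The fallback sets out from 14 and comes back at 16. It removes the benzyl groups before the C–C bond formation.
- Compound 14 is hydrogenolysed (H2, Pd/C, EtOAc/MeOH) to 2-(3,5-dimethoxy-4-methylphenoxy)-5-methoxy-4-methylbenzene-1,3-diol F5.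
- Ac2O/BF3·OEt2 (0 → 50 °C; O-acetylation, Fries shift and direct Friedel–Crafts acylation all converge on the same carbons) gives 3-acetyl-6-(2-acetyl-3,5-dimethoxy-4-methylphenoxy)-5-hydroxy-3-methoxy-2-methylphenyl-type monoacetate, that is the 2'-O-acetate of 16 F6.
- Its single non-chelated aryl acetate is removed with catalytic K2CO3 in MeOH to give 16.

**Further compounds**
F1 | step 5 | (±)-1-[2,6-bis(benzyloxy)-4-methoxy-3-methylphenyl]ethan-1-ol (racemic) | CC(O)c1c(OCc2ccccc2)cc(OC)c(C)c1OCc1ccccc1
F2 | step 5 | (±)-1-[2,6-bis(benzyloxy)-4-methoxy-3-methylphenyl]ethyl hydroperoxide (racemic) | CC(OO)c1c(OCc2ccccc2)cc(OC)c(C)c1OCc1ccccc1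
F3 | step 9 | (3,5-dimethoxy-4-methylphenyl)boronic acid | COc1cc(B(O)O)cc(OC)c1C
F4 | step 9 | (3,5-dimethoxy-4-methylphenyl)(4-methoxyphenyl)iodonium tetrafluoroborate | COc1ccc([I+]c2cc(OC)c(C)c(OC)c2)cc1.F[B-](F)(F)F
F5 | step 10 | 2-(3,5-dimethoxy-4-methylphenoxy)-5-methoxy-4-methylbenzene-1,3-diol | COc1cc(Oc2c(O)cc(OC)c(C)c2O)cc(OC)c1C
F6 | step 10 | 2'-O-acetate of 16 | COc1cc(Oc2c(OC(C)=O)c(C)c(OC)c(C(C)=O)c2O)c(C(C)=O)c(OC)c1C
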